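**Assumption:** locants follow spiro[4.5]decane numbering (C1 = CH–O-senecioyl, C3 = CH-isopropenyl, C5 = spiro atom, C6(CH3)=C7–C8(=O), C9 = CH–OAc, C10 = CH–CH3); the SMILES then reads (1S,3R,5S,9S,10R).

## Retrosynthetic overview

1. Target ⇐ enone alcohol 24 by C1 esterification and late α′-oxygenation/acetylation at C9 (trans to the C10 methyl).
2. 24 ⇐ spiro enone 21 by MeLi addition and oxidative 1,3-enone transposition (installs C6–CH3 and moves C=O to C8).
3. 21 ⇐ 19 by intramolecular enolate C-alkylation anti to the C10 methyl: this closes the five-membered ring (second ring) and sets the spiro centre.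
4. 19 ⇐ key intermolecular anti-aldol (C5–C1 bond) between the boron enolate of enone 5 and iodo aldehyde 16; it also sets C1.
5. 5 ⇐ crotonaldehyde + tert-butyl acetoacetate by organocatalytic Michael/aldol annulation (six-membered ring, formed first, sets C10); 16 ⇐ Evans deconjugative alkylation of an N-senecioyl oxazolidinone (sets C3).

## Route

Step 1
Reactants: 1 (E)-but-2-enal; 2 tert-butyl 3-oxobutanoate
Product: 5 (5S)-5-methylcyclohex-2-en-1-one, via tert-butyl (3S)-2-acetyl-3-methyl-5-oxopentanoate 3 (not isolated), via tert-butyl (6S)-6-methyl-2-oxocyclohex-3-ene-1-carboxylate 4 (not isolated)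
Conditions: (R)-2-[bis(3,5-bis(trifluoromethyl)phenyl)(trimethylsilyloxy)methyl]pyrrolidine (10 mol%), neat, rt; then TsOH·H2O (20 mol%), toluene, 80 °C
Reagents that add atoms: none
Why: Iminium-activated Michael addition of the acetoacetate carbon to the Si face of the crotonaldehyde β-carbon (the (R)-catalyst blocks the Re face) sets the methyl-bearing centre as (S), and acid then drives intramolecular aldol condensation, ester cleavage and decarboxylation (organocatalytic Robinson-type annulation); the sign of rotation is checked against the known (R)-antipode.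

Step 2
Reactants: 6 (4R)-4-benzyl-1,3-oxazolidin-2-one; 7 3-methylbut-2-enoyl chloride
Product: 9 (4R)-4-benzyl-3-(3-methylbut-2-enoyl)-1,3-oxazolidin-2-one, via lithium (4R)-4-benzyl-2-oxo-1,3-oxazolidin-3-ide 8 (not isolated)
Conditions: n-BuLi, THF, −78 °C; then 7, −78 → 0 °C
Reagents that add atoms: none
Why: N-acylation of the lithiated Evans auxiliary by the acid chloride; no stereocentre is formed.

Step 3
Reactants: 9 (4R)-4-benzyl-3-(3-methylbut-2-enoyl)-1,3-oxazolidin-2-one; 10 tert-butyl bromoacetate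
Product: 12 tert-butyl (3R)-3-{[(4R)-4-benzyl-2-oxo-1,3-oxazolidin-3-yl]carbonyl}-4-methylpent-4-enoate, via sodium (Z)-dienolate of the imide 11 (not isolated)
Conditions: NaN(SiMe3)2, THF, −78 °C; then 10, −78 → −40 °C
Reagents that add atoms: none
Why: γ-Deprotonation gives the chelated (Z)-dienolate, which is alkylated at the α-carbon on the face opposite the benzyl group (Evans deconjugative alkylation), creating the isopropenyl-bearing centre as (3R).

Step 4
Reactants: 12 tert-butyl (3R)-3-{[(4R)-4-benzyl-2-oxo-1,3-oxazolidin-3-yl]carbonyl}-4-methylpent-4-enoate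
Product: 13 tert-butyl (3R)-3-(hydroxymethyl)-4-methylpent-4-enoate
Conditions: LiBH4, H2O (1 equiv), Et2O, 0 °C
Reagents that add atoms: none
Why: LiBH4 reduces the activated imide carbonyl chemoselectively (the tert-butyl ester is inert) without touching the stereocentre.

Step 5
Reactants: 13 tert-butyl (3R)-3-(hydroxymethyl)-4-methylpent-4-enoate
Product: 14 tert-butyl (3R)-3-(iodomethyl)-4-methylpent-4-enoate
Conditions: PPh3, I2, imidazole, CH2Cl2, 0 °C → rt
Reagents that add atoms: iodine, [I][I]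
Why: Appel-type (Garegg–Samuelsson) iodination of the primary alcohol by SN2 at CH2, which leaves the adjacent stereocentre untouched.

Step 6
Reactants: 14 tert-butyl (3R)-3-(iodomethyl)-4-methylpent-4-enoate
Product: 16 (3R)-3-(iodomethyl)-4-methylpent-4-enal, via diisobutylaluminium hemiacetal of the ester 15 (not isolated)
Conditions: i-Bu2AlH (1.1 equiv), CH2Cl2, −78 °C; then 1 M HCl, −78 → 0 °C
Reagents that add atoms: none
Why: Partial ester reduction works because the tetrahedral aluminium hemiacetal is stable at −78 °C and releases the aldehyde only on work-up; the alkyl iodide is inert under these conditions.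

Step 7
Reactants: 5 (5S)-5-methylcyclohex-2-en-1-one; 16 (3R)-3-(iodomethyl)-4-methylpent-4-enal
Product: 18 (5S,6S)-6-[(1S,3R)-1-hydroxy-3-(iodomethyl)-4-methylpent-4-en-1-yl]-5-methylcyclohex-2-en-1-one, via dicyclohexyl{[(3S)-3-methylcyclohexa-1,5-dien-1-yl]oxy}borane 17 (not isolated)
Conditions: (c-C6H11)2BCl, Et3N, Et2O, −78 → 0 °C; then 16, −78 °C; then MeOH, pH 7 buffer, H2O2, 0 °C
Reagents that add atoms: none
Why: The (E)-configured cross-conjugated boron enolate adds to the aldehyde through a Zimmerman–Traxler chair on the face trans to the adjacent ring methyl (intermolecular boron aldol reaction), giving the 5,6-trans anti aldol and thereby the (1S) carbinol centre that becomes C1 of the target.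

Step 8
Reactants: 18 (5S,6S)-6-[(1S,3R)-1-hydroxy-3-(iodomethyl)-4-methylpent-4-en-1-yl]-5-methylcyclohex-2-en-1-one
Product: 19 (5S,6S)-6-[(1S,3R)-1-{[tert-butyl(dimethyl)silyl]oxy}-3-(iodomethyl)-4-methylpent-4-en-1-yl]-5-methylcyclohex-2-en-1-one
Conditions: t-BuMe2SiOTf, 2,6-lutidine, CH2Cl2, −78 °C
Reagents that add atoms: tert-butyldimethylsilyl trifluoromethanesulfonate, CC(C)(C)[Si](C)(C)OS(=O)(=O)C(F)(F)F
Why: Low-temperature O-silylation caps the aldol hydroxyl (no retro-aldol, no O-alkylation later) with a bulky, non-chelating group; no stereocentre changes.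

Step 9
Reactants: 19 (5S,6S)-6-[(1S,3R)-1-{[tert-butyl(dimethyl)silyl]oxy}-3-(iodomethyl)-4-methylpent-4-en-1-yl]-5-methylcyclohex-2-en-1-one
Product: 21 (1S,3R,5R,10S)-1-{[tert-butyl(dimethyl)silyl]oxy}-10-methyl-3-(prop-1-en-2-yl)spiro[4.5]dec-7-en-6-one, via lithium dienolate of the silyl ether 20 (not isolated)
Conditions: LiN(i-Pr)2 (1.15 equiv), THF, −78 °C; then DMPU, −78 → −30 °C
Reagents that add atoms: none
Why: Kinetic α′-deprotonation regenerates the enolate at the former aldol carbon and 5-exo-tet C-alkylation by the primary iodide occurs anti to the pseudoaxial ring methyl (Stork-type intramolecular enolate alkylation), so at the spiro centre the new CH2 arm is trans and the silyloxy-bearing arm cis to that methyl; in the anti-aldol series allylic strain already holds the iodoalkyl chain on the face opposite the methyl.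

Step 10
Reactants: 21 (1S,3R,5R,10S)-1-{[tert-butyl(dimethyl)silyl]oxy}-10-methyl-3-(prop-1-en-2-yl)spiro[4.5]dec-7-en-6-one
Product: 22 (1S,3R,5R,10S)-1-{[tert-butyl(dimethyl)silyl]oxy}-6,10-dimethyl-3-(prop-1-en-2-yl)spiro[4.5]dec-7-en-6-ol (C6 epimers)
Conditions: MeLi, Et2O, −78 → 0 °C; then H2O
Reagents that add atoms: methyllithium, [Li]C
Why: MeLi adds 1,2 to the enone carbonyl (no α-hydrogen on the spiro side), and the configuration of the new carbinol is irrelevant because it is erased in the next step.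

Step 11
Reactants: 22 (1S,3R,5R,10S)-1-{[tert-butyl(dimethyl)silyl]oxy}-6,10-dimethyl-3-(prop-1-en-2-yl)spiro[4.5]dec-7-en-6-ol
Product: 23 (1S,3R,5S,10S)-1-{[tert-butyl(dimethyl)silyl]oxy}-6,10-dimethyl-3-(prop-1-en-2-yl)spiro[4.5]dec-6-en-8-one
Conditions: [C5H5NH][CrO3Cl] (pyridinium chlorochromate), 4 Å MS, CH2Cl2, rt
Reagents that add atoms: none
Why: Babler–Dauben oxidative 1,3-transposition of the tertiary allylic alcohol gives the 3-methyl enone with the carbonyl at C8; silyl ether and isopropenyl group tolerate the oxidant and no stereocentre is affected.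

Step 12
Reactants: 23 (1S,3R,5S,10S)-1-{[tert-butyl(dimethyl)silyl]oxy}-6,10-dimethyl-3-(prop-1-en-2-yl)spiro[4.5]dec-6-en-8-one
Product: 24 (1S,3R,5S,10S)-1-hydroxy-6,10-dimethyl-3-(prop-1-en-2-yl)spiro[4.5]dec-6-en-8-one
Conditions: HF·pyridine, pyridine, THF, 0 °C → rt
Reagents that add atoms: none
Why: Buffered fluoride desilylation frees the secondary alcohol; the ketone is now remote, so no retro-aldol pathway exists.

Step 13
Reactants: 24 (1S,3R,5S,10S)-1-hydroxy-6,10-dimethyl-3-(prop-1-en-2-yl)spiro[4.5]dec-6-en-8-one; 7 3-methylbut-2-enoyl chloride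
Product: 25 (1S,3R,5S,10S)-6,10-dimethyl-8-oxo-3-(prop-1-en-2-yl)spiro[4.5]dec-6-en-1-yl 3-methylbut-2-enoate
Conditions: pyridine, 4-(dimethylamino)pyridine (cat.), CH2Cl2, 0 °C → rt
Reagents that add atoms: none
Why: Nucleophile-catalysed O-acylation proceeds with retention at C1, and using pyridine as the only base limits deconjugation of the senecioyl group through a vinylketene.

Step 14
Reactants: 25 (1S,3R,5S,10S)-6,10-dimethyl-8-oxo-3-(prop-1-en-2-yl)spiro[4.5]dec-6-en-1-yl 3-methylbut-2-enoate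
Product: 27 (1S,3R,5S,9S,10R)-9-hydroxy-6,10-dimethyl-8-oxo-3-(prop-1-en-2-yl)spiro[4.5]dec-6-en-1-yl 3-methylbut-2-enoate, via lithium dienolate of the enone ester 26 (not isolated)
Conditions: LiN(i-Pr)2 (1.1 equiv), THF, −78 °C; then 2-(phenylsulfonyl)-3-phenyloxaziridine, −78 °C; then AcOH
Reagents that add atoms: 2-(phenylsulfonyl)-3-phenyloxaziridine, O=S(=O)(N1OC1c1ccccc1)c1ccccc1
Why: Kinetic α′-deprotonation gives the cross-conjugated enolate (the ketone is far more acidic than the ester), which the Davis oxaziridine hydroxylates on the face opposite the adjacent C10 methyl, giving the trans (9S) alcohol.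

Step 15
Reactants: 27 (1S,3R,5S,9S,10R)-9-hydroxy-6,10-dimethyl-8-oxo-3-(prop-1-en-2-yl)spiro[4.5]dec-6-en-1-yl 3-methylbut-2-enoate
Product: 28 (1S,3R,5S,9S,10R)-9-(acetyloxy)-6,10-dimethyl-8-oxo-3-(prop-1-en-2-yl)spiro[4.5]dec-6-en-1-yl 3-methylbut-2-enoate
Conditions: Ac2O, pyridine, 4-(dimethylamino)pyridine (cat.), CH2Cl2, 0 °C
Reagents that add atoms: acetic anhydride, CC(=O)OC(C)=O
Why: Mild acetylation of the secondary α-hydroxy ketone with retention at C9 gives the target.

## Compound list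

1 | (E)-but-2-enal (crotonaldehyde) | C/C=C/C=O | starting material
2 | tert-butyl 3-oxobutanoate | CC(=O)CC(=O)OC(C)(C)C | starting material
3 | tert-butyl (3S)-2-acetyl-3-methyl-5-oxopentanoate (C2 epimers) | CC(=O)C(C(=O)OC(C)(C)C)[C@@H](C)CC=O | intermediate
4 | tert-butyl (6S)-6-methyl-2-oxocyclohex-3-ene-1-carboxylate (C1 epimers) | CC(C)(C)OC(=O)C1C(=O)C=CC[C@@H]1C | intermediate
5 | (5S)-5-methylcyclohex-2-en-1-one | O=C1C=CC[C@H](C)C1 | intermediate
6 | (4R)-4-benzyl-1,3-oxazolidin-2-one | O=C1N[C@H](Cc2ccccc2)CO1 | starting material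
7 | 3-methylbut-2-enoyl chloride (senecioyl chloride) | CC(C)=CC(Cl)=O | starting material
8 | lithium (4R)-4-benzyl-2-oxo-1,3-oxazolidin-3-ide (N–Li salt of 6) | [Li]N1[C@H](Cc2ccccc2)COC1=O | intermediate
9 | (4R)-4-benzyl-3-(3-methylbut-2-enoyl)-1,3-oxazolidin-2-one | CC(C)=CC(=O)N1[C@H](Cc2ccccc2)COC1=O | intermediate
10 | tert-butyl bromoacetate | BrCC(=O)OC(C)(C)C | starting material
11 | sodium (Z)-dienolate of 9 (O–Na on the acyl oxygen, C1=C2 enolate bond, isopropenyl at C2) | C=C(C)/C=C(\O[Na])N1[C@H](Cc2ccccc2)COC1=O | intermediate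
12 | tert-butyl (3R)-3-{[(4R)-4-benzyl-2-oxo-1,3-oxazolidin-3-yl]carbonyl}-4-methylpent-4-enoate | C=C(C)[C@@H](CC(=O)OC(C)(C)C)C(=O)N1[C@H](Cc2ccccc2)COC1=O | intermediate
13 | tert-butyl (3R)-3-(hydroxymethyl)-4-methylpent-4-enoate | C=C(C)[C@@H](CC(=O)OC(C)(C)C)CO | intermediate
14 | tert-butyl (3R)-3-(iodomethyl)-4-methylpent-4-enoate | C=C(C)[C@@H](CC(=O)OC(C)(C)C)CI | intermediate
15 | {[(3R)-1-tert-butoxy-3-(iodomethyl)-4-methylpent-4-en-1-yl]oxy}bis(2-methylpropyl)alumane (aluminium hemiacetal of 14) | C=C(C)[C@@H](CC(O[Al](CC(C)C)CC(C)C)OC(C)(C)C)CI | intermediate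
16 | (3R)-3-(iodomethyl)-4-methylpent-4-enal | C=C(C)[C@@H](CC=O)CI | intermediate
17 | dicyclohexyl{[(3S)-3-methylcyclohexa-1,5-dien-1-yl]oxy}borane (α′ boron enolate of 5) | C1=C(OB(C2CCCCC2)C2CCCCC2)C=CC[C@@H]1C | intermediate
18 | (5S,6S)-6-[(1S,3R)-1-hydroxy-3-(iodomethyl)-4-methylpent-4-en-1-yl]-5-methylcyclohex-2-en-1-one | C=C(C)[C@H](CI)C[C@H](O)[C@H]1C(=O)C=CC[C@@H]1C | intermediate
19 | (5S,6S)-6-[(1S,3R)-1-{[tert-butyl(dimethyl)silyl]oxy}-3-(iodomethyl)-4-methylpent-4-en-1-yl]-5-methylcyclohex-2-en-1-one | C=C(C)[C@H](CI)C[C@H](O[Si](C)(C)C(C)(C)C)[C@H]1C(=O)C=CC[C@@H]1C | intermediate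
20 | lithium dienolate of 19 (O–Li on the ring oxygen, enolate C=C to the ring carbon bearing the side chain) | C=C(C)[C@H](CI)C[C@H](O[Si](C)(C)C(C)(C)C)C1=C(O[Li])C=CC[C@@H]1C | intermediate
21 | (1S,3R,5R,10S)-1-{[tert-butyl(dimethyl)silyl]oxy}-10-methyl-3-(prop-1-en-2-yl)spiro[4.5]dec-7-en-6-one | C=C(C)[C@H]1C[C@H](O[Si](C)(C)C(C)(C)C)[C@]2(C1)C(=O)C=CC[C@@H]2C | intermediate
22 | (1S,3R,5R,10S)-1-{[tert-butyl(dimethyl)silyl]oxy}-6,10-dimethyl-3-(prop-1-en-2-yl)spiro[4.5]dec-7-en-6-ol (C6 epimers) | C=C(C)[C@H]1C[C@H](O[Si](C)(C)C(C)(C)C)[C@]2(C1)C(C)(O)C=CC[C@@H]2C | intermediate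
23 | (1S,3R,5S,10S)-1-{[tert-butyl(dimethyl)silyl]oxy}-6,10-dimethyl-3-(prop-1-en-2-yl)spiro[4.5]dec-6-en-8-one | C=C(C)[C@H]1C[C@H](O[Si](C)(C)C(C)(C)C)[C@]2(C1)C(C)=CC(=O)C[C@@H]2C | intermediate
24 | (1S,3R,5S,10S)-1-hydroxy-6,10-dimethyl-3-(prop-1-en-2-yl)spiro[4.5]dec-6-en-8-one | C=C(C)[C@H]1C[C@H](O)[C@]2(C1)C(C)=CC(=O)C[C@@H]2C | intermediate
25 | (1S,3R,5S,10S)-6,10-dimethyl-8-oxo-3-(prop-1-en-2-yl)spiro[4.5]dec-6-en-1-yl 3-methylbut-2-enoate | C=C(C)[C@H]1C[C@H](OC(=O)C=C(C)C)[C@]2(C1)C(C)=CC(=O)C[C@@H]2C | intermediate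
26 | lithium dienolate of 25 (O–Li on the C8 oxygen, C8=C9 enolate bond, C6=C7 retained) | C=C(C)[C@H]1C[C@H](OC(=O)C=C(C)C)[C@]2(C1)C(C)=CC(O[Li])=C[C@@H]2C | intermediate
27 | (1S,3R,5S,9S,10R)-9-hydroxy-6,10-dimethyl-8-oxo-3-(prop-1-en-2-yl)spiro[4.5]dec-6-en-1-yl 3-methylbut-2-enoate | C=C(C)[C@H]1C[C@H](OC(=O)C=C(C)C)[C@]2(C1)C(C)=CC(=O)[C@@H](O)[C@@H]2C | intermediate
28 | (1S,3R,5S,9S,10R)-9-(acetyloxy)-6,10-dimethyl-8-oxo-3-(prop-1-en-2-yl)spiro[4.5]dec-6-en-1-yl 3-methylbut-2-enoate (CNP0218315.1) | C=C(C)[C@H]1C[C@H](OC(=O)C=C(C)C)[C@]2(C1)C(C)=CC(=O)[C@@H](OC(C)=O)[C@@H]2C | target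

## Step count and risks

Total step count: 15. Longest linear sequence: 14 steps (steps 2–6, then 7–15); the ring fragment 5 joins after one step.

**Most likely to fail, in order:**

**Step 9 (spirocyclisation).** The enolate 20 carries a β-silyloxy group and can eliminate it (E1cB) in competition with the 5-exo alkylation; the iodide, DMPU and low temperature are chosen to favour alkylation. Fallback: set out from 18 without silylation. Two equivalents of LiN(i-Pr)2 (THF/DMPU, −78 to −20 °C) give the dilithium alkoxide-enolate of 18 F1, whose β-oxygen is an alkoxide that cannot be expelled. C-alkylation then gives (1S,3R,5R,10S)-1-hydroxy-10-methyl-3-(prop-1-en-2-yl)spiro[4.5]dec-7-en-6-one F2. Silylation (t-BuMe2SiOTf, 2,6-lutidine) brings it back to the route at 21. The weak points of this fallback are O-alkylation to a tetrahydrofuran and lithium chelation placing the chain on the wrong face.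

**Step 7 (boron aldol).** Soft enolisation of the enone must occur at the α′ carbon and not at the γ position, and the anti/trans selectivity is argued by analogy with cyclohexanone boron enolates rather than demonstrated on this enone. A wrong carbinol epimer is the mismatched substrate for step 9. Fallback: set out from 5. α′-Bromination with PhNMe3Br3 (THF, 0 °C) gives (5S)-6-bromo-5-methylcyclohex-2-en-1-one F3. CrCl2 (divalent chromium, 2.2 equiv, THF, rt) inserts into the C–Br bond and gives dichloro{[(3S)-3-methylcyclohexa-1,5-dien-1-yl]oxy}chromium F4 regiospecifically. This trivalent chromium enolate adds to 16 through a closed transition state (chromium Reformatsky reaction, anti-selective) and comes back to the route at 18.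

**Step 14 (α′-hydroxylation).** γ-Deprotonation, attack of the enolate on the sulfonimine by-product or on the nearby ester, and imperfect facial control can all erode the yield. Fallback: set out from 25 and go directly to 28. Mn(OAc)3·2H2O (trivalent manganese) in benzene at reflux acetoxylates the α′ position of the enone, trans to the neighbouring methyl. This makes no new compound and skips 27 and step 15; its own risk is radical chemistry at the isopropenyl group.

## Further compounds

F1 | step 9 | dilithium alkoxide-enolate of 18 (O–Li on the carbinol oxygen and on the ring enolate oxygen) | C=C(C)[C@H](CI)C[C@H](O[Li])C1=C(O[Li])C=CC[C@@H]1C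
F2 | step 9 | (1S,3R,5R,10S)-1-hydroxy-10-methyl-3-(prop-1-en-2-yl)spiro[4.5]dec-7-en-6-one | C=C(C)[C@H]1C[C@H](O)[C@]2(C1)C(=O)C=CC[C@@H]2C
F3 | step 7 | (5S)-6-bromo-5-methylcyclohex-2-en-1-one | BrC1C(=O)C=CC[C@@H]1C
F4 | step 7 | dichloro{[(3S)-3-methylcyclohexa-1,5-dien-1-yl]oxy}chromium | C1=C(O[Cr](Cl)Cl)C=CC[C@@H]1C
F0 | step 14 | none | none
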